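The readings are simulated from invented constants; scatter was added.

Late in a run the number that matters is the fraction of free monomer lost per hour, the pseudo-first-order rate constant, so I reckon with that rate throughout.

| flask | free monomer | initiator | impurity | remark | time |
|---|---|---|---|---|---|
| Monday's | 1 M | 0.24 mol% (in portions, 2) | 0.42 mM | run made earlier; portions every 3.0 h |  |
| Friday's | 1 M | 0.24 mol% (in portions, 2) | 0.61 mM | run made earlier; portions every 3.0 h |  |
| Saturday's | 1 M | 0.24 mol% (in portions, 2) | 0.66 mM | run made earlier; portions every 3.0 h |  |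
| Sunday's | 1.6 M | 0.24 mol% (in portions, 2) | 0.48 mM | run made earlier; portions every 3.0 h |  |
| ochre | 1.0 M | 0.24 mol% (in portions, 2) | 0.48 mM | the portions of initiator follow each other after 3.0 h, the first at the start | 8.0 h |
| red | 1.5 M | 0.24 mol% | 0.80 mM | everything together at the start | 8.0 h |

| run | time / h | monomer in chains / % | free monomer / % |
|---|---|---|---|
| Monday's | 0.333 | 0.6 | 99.0 |
| Monday's | 0.667 | 1.7 | 98.0 |
| Monday's | 1.00 | 3.5 | 96.0 |
| Monday's | 2.00 | 13.3 | 86.6 |
| Monday's | 4.00 | 38.7 | 61.4 |
| Friday's | 0.833 | 2.2 | 98.2 |
| Friday's | 1.50 | 5.7 | 93.2 |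
| Friday's | 2.50 | 13.9 | 85.2 |
| Friday's | 3.00 | 19.2 | 80.8 |
| Friday's | 4.00 | 32.3 | 67.8 |
| Saturday's | 0.333 | 0.6 | 99.6 |
| Saturday's | 0.667 | 1.2 | 98.8 |
| Saturday's | 1.00 | 3.3 | 97.5 |
| Saturday's | 2.00 | 9.5 | 90.3 |
| Saturday's | 4.00 | 30.5 | 69.3 |
| Sunday's | 0.333 | 1.4 | 98.4 |
| Sunday's | 0.667 | 5.6 | 94.9 |
| Sunday's | 1.00 | 10.0 | 89.2 |
| Sunday's | 2.00 | 29.4 | 70.0 |
| Sunday's | 4.00 | 66.0 | 34.0 |

(standard deviation of a reading: 0.3 percentage points)

- what was read earlier has a scatter of 0.3 percentage points, one standard deviation
- where the amount of free monomer changes, what is given in equivalents or mol% on it follows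

- the flask that ends with the higher amount of monomer in chains, in percent of the free monomer charged, or "neither" when 2 percentage points or less lies between them (ochre / red / neither)
- final monomer in chains, as a percentage of the free monomer charged, in ochre
- final monomer in chains, as a percentage of the free monomer charged, in red

1. Monday's flask loses free monomer at 0.0408 h⁻¹ over its first hour and at 0.172 h⁻¹ from 2.00 h to 4.00 h. The rate therefore climbs by a factor of 4.22.

2. Monday's and Saturday's runs differ in impurity by 0.240 mM. I take a first portion equal to the impurity as the zero of the scale, with no rate. The log ratio of their free monomer then gives the accumulated loss per mM of initiator past the impurity: 0.174 mM⁻¹ by 2.00 h and 0.504 mM⁻¹ by 4.00 h.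

3. The growth between these readings is the rate gain, the rate added by each mM past the impurity at 1 M free monomer: 0.165 mM⁻¹ h⁻¹. It is read from two runs and carries their scatter.

4. In ochre I count the impurity mole for mole against the first portion. That cuts the portion from 1.20 mM to 0.720 mM, a factor of 0.600. I leave the second portion whole, starting at 3.0 h.

5. Extending the gain in a straight line, a mM of the first portion has earned 1.16 mM⁻¹ by 8.0 h, and a mM of the second 0.669 mM⁻¹. Ochre's accumulated loss is 1.64, so I expect 80.6 % in chains.

6. Red has 2.80 mM past the impurity from the start. Carrying the gain unchanged to 1.5 M, which is an assumption, I expect 96.2 %. I therefore expect red to end higher, by 16 percentage points.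

The forecast, holding that “the impurity appears to destroy initiator stoichiometrically”, gives 78 % for ochre, 93 % for red, and red as the higher.

    free monomer + living end → monomer in chains + living end, rate k1*[living end]*[free monomer] (k = 4.60 L mol⁻¹ min⁻¹)
    initiator + impurity → spent initiator (k = 2100 L mol⁻¹ min⁻¹)
    free monomer + initiator → living end + monomer in chains (k = 0.00730 L mol⁻¹ min⁻¹)

Ochre ends at 83.2 % and red at 98.5 %, so red is the higher. Ochre still has 63.5 % free monomer at 4.00 h. The gain on its 1.92 mM past the impurity gives a reckoned rate of 0.317 h⁻¹, and over the remaining 4.00 h that rate gives 17.9 %; the flask has 16.8 %.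

The neighbour of ochre with 1.2 × 10⁻⁴ M impurity has 0.360 mM more of its first portion past the impurity, so the same reckoning takes ochre's free monomer down to 11.0 %. The computed flask has 11.2 % free monomer and 88.8 % in chains.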